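## Analysis of the target

Target 31 (CNP0252711.1) is a spirodienone sesquineolignan. Ring A is a 3-methoxycyclohexa-2,5-dien-4-one (C1–C6, C1 the spiro atom, C3–OMe, C4=O) and shares C1 with an oxolane, ring B (O–C7–C1–C8'–C7'). Ring B carries a guaiacyl group at C7', the hydroxymethyl carbon C9' at C8', and at C7 the chain C8–C9, whose C8 oxygen is the aryl ether of dihydroconiferyl alcohol and whose C9 is a primary alcohol. The five stereocentres are 1S,7S,8S,7'S,8'R. On ring B the aryl group at C7' is trans to C9' and, across the ring oxygen, trans to the C7 chain, so C9' and the C7 chain are cis. C1 is stereogenic only because the two ring A arms differ by the C3 methoxy group; the methoxylated arm (C2=C3) lies on the face of ring B that carries C9' and the C7 chain. Sensitive features are the cross-conjugated dienone (an acceptor for the internal hydroxyls, and acid-labile), its enol ether, the benzylic C7'–O bond next to an electron-rich ring, and the free phenol. The difficulty lies in a quaternary spiro centre flanked by two stereocentres and carrying two almost identical arms, a 2,5-trans oxolane that simple ring closures do not favour, and a hindered secondary aryl ether at C8. The strategy rests on ring B: its O–C7 and C7'–C8' bonds lie on either side of C1, so both can be made from two arms on an achiral cyclohexa-2,5-diene, and the C9' hydroxyl, cis to one ring A arm only, can later tell the arms apart.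

## Retrosynthetic reasoning

31 ⇒ 30. The phenol and the C9 and side-chain primary alcohols are masked to the end as silyl ethers; 30 differs from 31 only by these three groups, removed in one buffered desilylation. Nothing stereochemical happens here.

30 ⇒ 28 ⇒ 27. The methoxy enone arm of 30 is the methyl ether of a diosphenol (29). A diosphenol is what a ketone with an α-hydroxyl and a β-alkoxy leaving group gives on β-elimination, so the C3–OCH3 bond is cut and O9' is reconnected to C2, giving 28. 28 comes from 27 by hydroxylation of its only possible enolate (C3). The gain is that the methoxy group enters on one defined arm without an external reagent having to choose between two enones.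

27 ⇒ 26 ⇒ 25. Cutting O9'–C2 leads to hydroxy dienone 26, in which the ring A arms are identical and C1 is not yet a stereocentre. C9' sits on C8', next to C1 and on one face of ring B, so its hydroxyl can only add to the arm on that face. The forward reaction must be intramolecular, and C9'–OH must be the only free hydroxyl; hence it is kept as the acetate in 25 until the dienone exists.

25 ⇒ 24. The C4 carbonyl is traced back to a doubly allylic CH2. A 1,4-diene with a quaternary C1 survives Lewis acid, hydride and Mitsunobu conditions that a dienone would not, so the oxidation is placed after those steps.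

24 ⇒ 20 + 23. The C8–O(aryl) bond is cut. The forward reaction is an etherification with inversion, so 20 must hold the 8R carbinol, which is the configuration an E-derived epoxide delivers. The third aromatic unit enters late as phenol 23, made from 21.

20 ⇒ 19 ⇒ 18. The acetate comes from the primary hydroxyl of diol 19, and that hydroxyl from the imide carbonyl of 18 by reductive removal of the auxiliary, which returns 9.

18 ⇒ 14 + 16. This is the central disconnection: the C7'–C8' bond (aldol) and the O–C7 bond (epoxide opening) are cut, removing ring B and three stereocentres at once. Each centre is traced to a reagent: C8' and C7' to the oxazolidinone of 14, C7 to the epoxide of 14 with inversion. C1 in 14 carries two identical ring arms, so no mismatch with the ring can arise. Aldehyde 16 is silylated vanillin (15).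

14 ⇒ 13 ⇒ 12 ⇒ 11. The silyl ether comes from epoxy alcohol 13, this from E-allylic alcohol 12 by Sharpless asymmetric epoxidation, and 12 from enal 11 by 1,2-reduction. The imide is installed before the epoxide because a free γ,δ-epoxy acid would lactonise.

11 ⇒ 8 + 9; 8 ⇒ 7 ⇒ 5 + 6. The imide is made from acid 8 and auxiliary 9; 8 comes from tert-butyl ester 7, and the enal from aldehyde 5 by a two-carbon Wittig reaction with 6. An enal is chosen over an enoate so that the later reduction does not endanger the imide.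

5 ⇒ 3 ⇒ 1 + 2. Aldehyde 5 is the reduced form of acid 3, and 3 is the Birch reductive alkylation product of 1 with 2. This single step creates the quaternary C1, the 2,5-diene, and two arms of different oxidation level.

## Alternatives that were turned down

Alternative 1: Ring A is cut at C1–C2 and C5–C6. In the forward direction 2-(2,2-dimethoxyethyl)prop-2-enal A1 and the aminosiloxydiene A2 would combine in a catalytic asymmetric Diels–Alder reaction to give, after acidic work-up, the formyl cyclohexenone A3 (formyl = C7, acetal arm = C8'). In its favour, the absolute configuration of C1 is set catalytically in the first C–C bond-forming step, and the two ring arms are different from the start. On that point it is stronger than the chosen route, where C1 is fixed only in step 16. Against it, C7, C8, C7' and C8' must then all be built on the aldehyde and the acetal arm next to a quaternary centre whose two ring arms differ only remotely, so substrate control would be weak and each centre would need its own reagent-controlled step. Ring A would still need the C3 methoxy group and the C5=C6 double bond, and an α-branched acrolein with a bulky substituent is a demanding dienophile for enantioselective catalysis. The chosen strategy instead offers three ring B centres from one operation and a C1 centre set by an internal relay, in fewer steps overall.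

Alternative 2: Ring A is cut at C1–C6 and C2–C3. The enamine of the preformed ring B carbaldehyde A4 would add through C1 to 1-methoxybut-3-en-2-one A5, and aldol condensation would close the 2-methoxycyclohexenone A6. In its favour, the methoxy enone arrives with its oxygen in place and the arms differentiated, with no late C–H oxidation or arm selection; here it is stronger than the chosen route. Attack anti to the two cis substituents at C7 and C8' would also give the right C1 configuration. Against it, A4 is itself an oxolane with four stereocentres that needs a long stereocontrolled synthesis. Its ring oxygen is β to the enamine carbon, so β-elimination with ring opening competes with the hindered Michael addition. The aldol step must choose between two enolisable positions of the ketone, and the C5=C6 double bond still has to be introduced. The chosen strategy builds ring B and its centres directly on an achiral core and never exposes a β-alkoxy aldehyde to enamine conditions.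

Alternative 3: Ring B is cut at O–C7 and C1–C8'. Under zerovalent palladium, the para-quinone methide A7 and the trans aryl vinyl oxirane A8 would react. The ring-opened alkoxide would add to C7, and the resulting phenolate would attack the allylpalladium unit through its para carbon, giving the spirodienone A9 with a vinyl group at C8'. This is the most convergent plan and clearly the shortest: ring B, the spiro centre and the methoxy dienone appear in one step from fragments holding nearly all the carbons. Against it, C7, C1 and C8' would form in a stepwise ionic cascade. The addition at C7 would be guided only by the adjacent C8 centre, the allylpalladium intermediate can equilibrate and so loosen the C7'/C8' relation, and nothing directs the face of the phenolate at C1. A7 carries a C8 hydrogen and can tautomerise to a vinyl phenol, and the vinyl group would later have to be cleaved to CH2OH beside a dienone and electron-rich arenes. The chosen strategy is longer, but each of its stereocentres has a named controlling element.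

Key step: step 10

Remark: lignan locants are used throughout (ring A C1–C6, ring B O–C7–C1–C8'–C7', chain C8–C9 on C7, C9' on C8'); in the oxaspiro names C7 = position 1, C7' = 3, C8' = 4, C1 = 5. Compounds 6, 9 and 21 are assumed to be purchased. C3 of 28 may form as either epimer and is destroyed in step 18.

## Steps

Step 1
Reactants: 1 benzoic acid; 2 tert-butyl bromoacetate
Product: 3 1-(2-tert-butoxy-2-oxoethyl)cyclohexa-2,5-diene-1-carboxylic acid
Conditions: Li, NH3(l)/THF, −78 °C; then 2, −78 °C; NH4Cl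
Reagents that add atoms: none
Why: Birch reductive alkylation: the carboxylate-stabilised cyclohexadienyl dianion is alkylated at C1 by the bromoacetate, creating the quaternary carbon and the 2,5-diene in one operation; the tert-butyl ester resists the amide base present.

Step 2
Reactants: 3 1-(2-tert-butoxy-2-oxoethyl)cyclohexa-2,5-diene-1-carboxylic acid
Product: 5 tert-butyl 2-(1-formylcyclohexa-2,5-dien-1-yl)acetate, via acid chloride 4 (not isolated)
Conditions: 1-chloro-N,N,2-trimethylprop-1-en-1-amine, CH2Cl2, 0 °C → rt; then LiAlH(OtBu)3, THF, −78 °C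
Reagents that add atoms: none
Why: The neutral chloroenamine forms the hindered acid chloride without acid that would cleave the tert-butyl ester; reduction of an acid chloride with LiAlH(OtBu)3 stops at the aldehyde at low temperature and leaves the ester.

Step 3
Reactants: 5 tert-butyl 2-(1-formylcyclohexa-2,5-dien-1-yl)acetate; 6 (triphenylphosphoranylidene)acetaldehyde
Product: 7 tert-butyl 2-{1-[(E)-3-oxoprop-1-en-1-yl]cyclohexa-2,5-dien-1-yl}acetate
Conditions: 6 (1.1 equiv), toluene, 80 °C
Reagents that add atoms: none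
Why: Wittig olefination with a formyl-stabilised ylide gives the (E)-enal; the aldehyde cannot enolise, and a near-stoichiometric amount of ylide limits a second homologation.

Step 4
Reactants: 7 tert-butyl 2-{1-[(E)-3-oxoprop-1-en-1-yl]cyclohexa-2,5-dien-1-yl}acetate
Product: 8 2-{1-[(E)-3-oxoprop-1-en-1-yl]cyclohexa-2,5-dien-1-yl}acetic acid
Conditions: CF3CO2H/CH2Cl2 (1:4), 0 °C → rt
Reagents that add atoms: none
Why: Acidolysis of the tert-butyl ester with loss of isobutene; the ester is exchanged here because no acid-labile group is present yet and the enal and isolated ring alkenes are not protonated under these conditions.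

Step 5
Reactants: 8 2-{1-[(E)-3-oxoprop-1-en-1-yl]cyclohexa-2,5-dien-1-yl}acetic acid; 9 (S)-4-benzyloxazolidin-2-one
Product: 11 (S)-4-benzyl-3-(2-{1-[(E)-3-oxoprop-1-en-1-yl]cyclohexa-2,5-dien-1-yl}acetyl)oxazolidin-2-one, via mixed pivalic anhydride 10 (not isolated)
Conditions: t-BuCOCl, Et3N, THF, −20 °C; then 9, LiCl, −20 °C → rt
Reagents that add atoms: none
Why: Mixed-anhydride N-acylation of the oxazolidinone; the pivaloyl carbonyl is shielded, so the auxiliary takes the substrate acyl group, and the mild LiCl/Et3N conditions leave the enal untouched.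

Step 6
Reactants: 11 (S)-4-benzyl-3-(2-{1-[(E)-3-oxoprop-1-en-1-yl]cyclohexa-2,5-dien-1-yl}acetyl)oxazolidin-2-one
Product: 12 (S)-4-benzyl-3-(2-{1-[(E)-3-hydroxyprop-1-en-1-yl]cyclohexa-2,5-dien-1-yl}acetyl)oxazolidin-2-one
Conditions: NaBH4, CeCl3·7H2O, MeOH/THF, −78 °C
Reagents that add atoms: none
Why: Luche reduction: the CeCl3-activated enal undergoes fast 1,2-reduction at −78 °C, where the imide and the ring alkenes are not reduced.

Step 7
Reactants: 12 (S)-4-benzyl-3-(2-{1-[(E)-3-hydroxyprop-1-en-1-yl]cyclohexa-2,5-dien-1-yl}acetyl)oxazolidin-2-one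
Product: 13 (S)-4-benzyl-3-(2-{1-[(2R,3R)-3-(hydroxymethyl)oxiran-2-yl]cyclohexa-2,5-dien-1-yl}acetyl)oxazolidin-2-one
Conditions: Ti(OiPr)4, D-(−)-diisopropyl tartrate, t-BuOOH, 4 Å molecular sieves, CH2Cl2, −20 °C
Reagents that add atoms: tert-butyl hydroperoxide, CC(C)(C)OO
Why: Sharpless asymmetric epoxidation; with the D-tartrate the oxygen is delivered to the face of the (E)-allylic alcohol that gives the (2R,3R)-epoxy alcohol (C7 R, C8 R), and the ring alkenes, not being allylic alcohols, stay untouched.

Step 8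
Reactants: 13 (S)-4-benzyl-3-(2-{1-[(2R,3R)-3-(hydroxymethyl)oxiran-2-yl]cyclohexa-2,5-dien-1-yl}acetyl)oxazolidin-2-one
Product: 14 (S)-4-benzyl-3-[2-(1-{(2R,3R)-3-[(tert-butyldimethylsilyloxy)methyl]oxiran-2-yl}cyclohexa-2,5-dien-1-yl)acetyl]oxazolidin-2-one
Conditions: t-BuMe2SiCl, imidazole, CH2Cl2, 0 °C → rt
Reagents that add atoms: tert-butyldimethylsilyl chloride, CC(C)(C)[Si](C)(C)Cl
Why: Silylation of the primary alcohol removes the only free hydroxyl before boron enolate formation.

Step 9
Reactants: 15 vanillin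
Product: 16 3-methoxy-4-(triisopropylsilyloxy)benzaldehyde
Conditions: iPr3SiCl, imidazole, DMF, rt
Reagents that add atoms: triisopropylsilyl chloride, CC(C)[Si](Cl)(C(C)C)C(C)C
Why: Silylation of the phenol; the bulky triisopropylsilyl ether is chosen because it must survive carbonate in methanol and in acetone later (steps 16 and 18).

Step 10
Reactants: 14 (S)-4-benzyl-3-[2-(1-{(2R,3R)-3-[(tert-butyldimethylsilyloxy)methyl]oxiran-2-yl}cyclohexa-2,5-dien-1-yl)acetyl]oxazolidin-2-one; 16 3-methoxy-4-(triisopropylsilyloxy)benzaldehyde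
Product: 18 (S)-4-benzyl-3-{[(1S,3S,4S)-1-[(1R)-2-(tert-butyldimethylsilyloxy)-1-hydroxyethyl]-3-[3-methoxy-4-(triisopropylsilyloxy)phenyl]-2-oxaspiro[4.5]deca-6,9-dien-4-yl]carbonyl}oxazolidin-2-one, via syn-aldol adduct 17 (not isolated)
Conditions: Bu2BOTf, iPr2NEt, CH2Cl2, −78 → 0 °C; 16, −78 → 0 °C; NaH2PO4/Na2HPO4 buffer (pH 7), MeOH, 30% H2O2, 0 °C; then camphorsulfonic acid (0.1 equiv), CH2Cl2, 0 °C → rt
Reagents that add atoms: none
Why: Bu2BOTf and the amine give the Z-dibutylboron enolate of the imide, which adds to 16 through a closed chair (Zimmerman–Traxler) transition state; the closest known reaction type is the Evans boron syn-aldol reaction. The benzyl group of the auxiliary, with the two imide carbonyls opposed, shields one enolate face, so C8' and C7' are set together as the syn pair shown in 17 (auxiliary control), while C1 still carries two identical ring arms and exerts no bias of its own. After oxidative release of boron, the catalytic acid activates the epoxide and the C7' hydroxyl attacks C7, closing ring B by a 5-exo-tet cycloetherification, a known acid-catalysed hydroxy-epoxide closure. Attack is anti to the epoxide oxygen, so C7 is inverted (tartrate control, transferred through the epoxide) and C8 is left as the free 8R carbinol. The three reagent-set centres together dictate the 2,5-trans, 7',8'-trans oxolane. The step needs syn and facial selectivity in the aldol (auxiliary) and exo rather than 6-endo opening. Exo opening is favoured by the collinear trajectory to the proximal carbon, by the inductive deactivation of C8 by its CH2OSi neighbour, and by the geminal substitution at C1 that holds nucleophile and epoxide together. The epoxide should survive enolisation because the triflate is used near-stoichiometrically, amine-buffered and cold, and the silylated aryl group keeps the benzylic C7' position from ionising under the catalytic acid.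

Step 11
Reactants: 18 (S)-4-benzyl-3-{[(1S,3S,4S)-1-[(1R)-2-(tert-butyldimethylsilyloxy)-1-hydroxyethyl]-3-[3-methoxy-4-(triisopropylsilyloxy)phenyl]-2-oxaspiro[4.5]deca-6,9-dien-4-yl]carbonyl}oxazolidin-2-one
Product: 19 [(1S,3S,4R)-1-[(1R)-2-(tert-butyldimethylsilyloxy)-1-hydroxyethyl]-3-[3-methoxy-4-(triisopropylsilyloxy)phenyl]-2-oxaspiro[4.5]deca-6,9-dien-4-yl]methanol
Conditions: LiBH4, MeOH (1 equiv), THF, 0 °C
Reagents that add atoms: none
Why: Reductive cleavage of the N-acyloxazolidinone gives the C9' primary alcohol and returns the auxiliary; if the C8 alkoxide first acylates itself from the imide, the resulting lactone is reduced to the same diol.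

Step 12
Reactants: 19 [(1S,3S,4R)-1-[(1R)-2-(tert-butyldimethylsilyloxy)-1-hydroxyethyl]-3-[3-methoxy-4-(triisopropylsilyloxy)phenyl]-2-oxaspiro[4.5]deca-6,9-dien-4-yl]methanol
Product: 20 [(1S,3S,4R)-1-[(1R)-2-(tert-butyldimethylsilyloxy)-1-hydroxyethyl]-3-[3-methoxy-4-(triisopropylsilyloxy)phenyl]-2-oxaspiro[4.5]deca-6,9-dien-4-yl]methyl acetate
Conditions: AcCl (1.05 equiv), 2,4,6-collidine, CH2Cl2, −78 °C
Reagents that add atoms: acetyl chloride, CC(Cl)=O
Why: Selective acylation of the primary C9' hydroxyl at low temperature; the secondary C8 hydroxyl, flanked by ring B and the silyloxymethyl group, reacts far more slowly.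

Step 13
Reactants: 21 dihydroconiferyl alcohol
Product: 23 4-[3-(tert-butyldimethylsilyloxy)propyl]-2-methoxyphenol, via bis-silyl ether 22 (not isolated)
Conditions: t-BuMe2SiCl (2.2 equiv), imidazole, DMF, rt; then K2CO3, MeOH, rt
Reagents that add atoms: tert-butyldimethylsilyl chloride, CC(C)(C)[Si](C)(C)Cl
Why: Exhaustive silylation followed by carbonate/methanol cleavage of the aryl silyl ether alone, which is far more labile to basic methanol than the alkyl silyl ether, frees the phenol.

Step 14
Reactants: 20 [(1S,3S,4R)-1-[(1R)-2-(tert-butyldimethylsilyloxy)-1-hydroxyethyl]-3-[3-methoxy-4-(triisopropylsilyloxy)phenyl]-2-oxaspiro[4.5]deca-6,9-dien-4-yl]methyl acetate; 23 4-[3-(tert-butyldimethylsilyloxy)propyl]-2-methoxyphenol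
Product: 24 [(1S,3S,4R)-1-[(1S)-2-(tert-butyldimethylsilyloxy)-1-{4-[3-(tert-butyldimethylsilyloxy)propyl]-2-methoxyphenoxy}ethyl]-3-[3-methoxy-4-(triisopropylsilyloxy)phenyl]-2-oxaspiro[4.5]deca-6,9-dien-4-yl]methyl acetate
Conditions: PPh3, diisopropyl azodicarboxylate, toluene, 0 °C → rt
Reagents that add atoms: none
Why: Mitsunobu etherification: the phenol (pKa about 10) displaces the C8 oxyphosphonium ion by SN2 with inversion, turning the 8R carbinol into the 8S aryl ether of the target.

Step 15
Reactants: 24 [(1S,3S,4R)-1-[(1S)-2-(tert-butyldimethylsilyloxy)-1-{4-[3-(tert-butyldimethylsilyloxy)propyl]-2-methoxyphenoxy}ethyl]-3-[3-methoxy-4-(triisopropylsilyloxy)phenyl]-2-oxaspiro[4.5]deca-6,9-dien-4-yl]methyl acetate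
Product: 25 [(1S,3S,4R)-1-[(1S)-2-(tert-butyldimethylsilyloxy)-1-{4-[3-(tert-butyldimethylsilyloxy)propyl]-2-methoxyphenoxy}ethyl]-3-[3-methoxy-4-(triisopropylsilyloxy)phenyl]-8-oxo-2-oxaspiro[4.5]deca-6,9-dien-4-yl]methyl acetate
Conditions: (C5H5NH)2Cr2O7 (mediator), t-BuOOH, Celite, benzene, rt
Reagents that add atoms: tert-butyl hydroperoxide, CC(C)(C)OO
Why: Bis-allylic oxidation of a 3,3-disubstituted cyclohexa-1,4-diene to the cross-conjugated dienone: the doubly allylic C4–H bonds are the weakest in the molecule, the quaternary C1 blocks aromatisation, and the hydroperoxide is the terminal oxidant.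

Step 16
Reactants: 25 [(1S,3S,4R)-1-[(1S)-2-(tert-butyldimethylsilyloxy)-1-{4-[3-(tert-butyldimethylsilyloxy)propyl]-2-methoxyphenoxy}ethyl]-3-[3-methoxy-4-(triisopropylsilyloxy)phenyl]-8-oxo-2-oxaspiro[4.5]deca-6,9-dien-4-yl]methyl acetate
Product: 27 tricyclic enone (1S,2R,7S,8S,7'S,8'R) in which the C9' oxygen of 26 is bonded to C2 as a second cis-fused oxolane (O9'–C9'–C8'–C1–C2); C3 is CH2; the C4 ketone stays conjugated to C5=C6, via hydroxy dienone 26 (not isolated)
Conditions: K2CO3, MeOH, 0 °C → rt
Reagents that add atoms: none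
Why: Methanolysis of the acetate, then intramolecular oxa-Michael addition (5-exo-trig) of the C9' hydroxyl to the dienone; only the arm on the C9' face of ring B can be reached, since the other arm would need a trans-fused pair of five-membered rings, so C1 becomes 1S and the arm that will carry the methoxy group is marked, with C2 fixed by the cis ring fusion.

Step 17
Reactants: 27 tricyclic enone (1S,2R,7S,8S,7'S,8'R)
Product: 28 C3-hydroxy derivative of 27 (1S,2S,7S,8S,7'S,8'R; C3 either configuration)
Conditions: KN(SiMe3)2, THF, −78 °C; then 2-(phenylsulfonyl)-3-phenyloxaziridine, −78 °C; NH4Cl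
Reagents that add atoms: 2-(phenylsulfonyl)-3-phenyloxaziridine, O=S(=O)(c1ccccc1)N1OC1c1ccccc1
Why: Enolate hydroxylation with an N-sulfonyloxaziridine: C3 is the only enolisable position, so the potassium enolate forms there and is oxidised to the α-hydroxy ketone; should the enolate eject the C2 alkoxide, the alkoxide re-adds and only the enolate consumes the oxidant.

Step 18
Reactants: 28 C3-hydroxy derivative of 27
Product: 30 (1S,3S,4R,5S)-1-[(1S)-2-(tert-butyldimethylsilyloxy)-1-{4-[3-(tert-butyldimethylsilyloxy)propyl]-2-methoxyphenoxy}ethyl]-4-(hydroxymethyl)-7-methoxy-3-[3-methoxy-4-(triisopropylsilyloxy)phenyl]-2-oxaspiro[4.5]deca-6,9-dien-8-one, via diosphenol 29 (not isolated)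
Conditions: K2CO3, MeI, acetone, rt
Reagents that add atoms: iodomethane, CI
Why: Base-induced β-elimination (E1cB, retro-oxa-Michael) expels the C2 alkoxide from the α-hydroxy ketone, releasing the C9' hydroxyl and the diosphenol; its acidic enol is O-methylated under carbonate, which does not deprotonate the aliphatic hydroxyl.

Step 19
Reactants: 30 (1S,3S,4R,5S)-1-[(1S)-2-(tert-butyldimethylsilyloxy)-1-{4-[3-(tert-butyldimethylsilyloxy)propyl]-2-methoxyphenoxy}ethyl]-4-(hydroxymethyl)-7-methoxy-3-[3-methoxy-4-(triisopropylsilyloxy)phenyl]-2-oxaspiro[4.5]deca-6,9-dien-8-one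
Product: 31 (1S,3S,4R,5S)-1-[(1S)-2-hydroxy-1-[4-(3-hydroxypropyl)-2-methoxyphenoxy]ethyl]-3-(4-hydroxy-3-methoxyphenyl)-4-(hydroxymethyl)-7-methoxy-2-oxaspiro[4.5]deca-6,9-dien-8-one (CNP0252711.1)
Conditions: Bu4NF, AcOH, THF, 0 °C → rt
Reagents that add atoms: none
Why: Fluoride cleavage of the two primary silyl ethers and the aryl silyl ether; acetic acid buffers the medium so that the freed hydroxyls and phenol do not add to the dienone.

## Compound list

1 | benzoic acid | OC(=O)c1ccccc1 | starting material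
2 | tert-butyl bromoacetate | CC(C)(C)OC(=O)CBr | starting material
3 | 1-(2-tert-butoxy-2-oxoethyl)cyclohexa-2,5-diene-1-carboxylic acid | OC(=O)C1(CC(=O)OC(C)(C)C)C=CCC=C1 | intermediate
4 | 1-(2-tert-butoxy-2-oxoethyl)cyclohexa-2,5-diene-1-carbonyl chloride | ClC(=O)C1(CC(=O)OC(C)(C)C)C=CCC=C1 | intermediate (not isolated)
5 | tert-butyl 2-(1-formylcyclohexa-2,5-dien-1-yl)acetate | O=CC1(CC(=O)OC(C)(C)C)C=CCC=C1 | intermediate
6 | (triphenylphosphoranylidene)acetaldehyde | O=CC=P(c1ccccc1)(c1ccccc1)c1ccccc1 | starting material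
7 | tert-butyl 2-{1-[(E)-3-oxoprop-1-en-1-yl]cyclohexa-2,5-dien-1-yl}acetate | O=C/C=C/C1(CC(=O)OC(C)(C)C)C=CCC=C1 | intermediate
8 | 2-{1-[(E)-3-oxoprop-1-en-1-yl]cyclohexa-2,5-dien-1-yl}acetic acid | O=C/C=C/C1(CC(=O)O)C=CCC=C1 | intermediate
9 | (S)-4-benzyloxazolidin-2-one | O=C1N[C@@H](Cc2ccccc2)CO1 | starting material
10 | mixed anhydride of 8 with pivalic acid | O=C/C=C/C1(CC(=O)OC(=O)C(C)(C)C)C=CCC=C1 | intermediate (not isolated)
11 | (S)-4-benzyl-3-(2-{1-[(E)-3-oxoprop-1-en-1-yl]cyclohexa-2,5-dien-1-yl}acetyl)oxazolidin-2-one | O=C/C=C/C1(CC(=O)N2[C@@H](Cc3ccccc3)COC2=O)C=CCC=C1 | intermediate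
12 | (S)-4-benzyl-3-(2-{1-[(E)-3-hydroxyprop-1-en-1-yl]cyclohexa-2,5-dien-1-yl}acetyl)oxazolidin-2-one | OC/C=C/C1(CC(=O)N2[C@@H](Cc3ccccc3)COC2=O)C=CCC=C1 | intermediate
13 | (S)-4-benzyl-3-(2-{1-[(2R,3R)-3-(hydroxymethyl)oxiran-2-yl]cyclohexa-2,5-dien-1-yl}acetyl)oxazolidin-2-one | OC[C@H]1O[C@@H]1C1(CC(=O)N2[C@@H](Cc3ccccc3)COC2=O)C=CCC=C1 | intermediate
14 | (S)-4-benzyl-3-[2-(1-{(2R,3R)-3-[(tert-butyldimethylsilyloxy)methyl]oxiran-2-yl}cyclohexa-2,5-dien-1-yl)acetyl]oxazolidin-2-one | CC(C)(C)[Si](C)(C)OC[C@H]1O[C@@H]1C1(CC(=O)N2[C@@H](Cc3ccccc3)COC2=O)C=CCC=C1 | intermediate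
15 | vanillin | O=Cc1ccc(O)c(OC)c1 | starting material
16 | 3-methoxy-4-(triisopropylsilyloxy)benzaldehyde | O=Cc1ccc(O[Si](C(C)C)(C(C)C)C(C)C)c(OC)c1 | intermediate
17 | (S)-4-benzyl-3-[(2S,3S)-2-(1-{(2R,3R)-3-[(tert-butyldimethylsilyloxy)methyl]oxiran-2-yl}cyclohexa-2,5-dien-1-yl)-3-hydroxy-3-[3-methoxy-4-(triisopropylsilyloxy)phenyl]propanoyl]oxazolidin-2-one (syn-aldol adduct) | CC(C)(C)[Si](C)(C)OC[C@H]1O[C@@H]1C1(C=CCC=C1)[C@H](C(=O)N1[C@@H](Cc2ccccc2)COC1=O)[C@H](O)c1ccc(O[Si](C(C)C)(C(C)C)C(C)C)c(OC)c1 | intermediate (not isolated)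
18 | (S)-4-benzyl-3-{[(1S,3S,4S)-1-[(1R)-2-(tert-butyldimethylsilyloxy)-1-hydroxyethyl]-3-[3-methoxy-4-(triisopropylsilyloxy)phenyl]-2-oxaspiro[4.5]deca-6,9-dien-4-yl]carbonyl}oxazolidin-2-one (7S,8R,7'S,8'S) | C1=CCC=CC12[C@H](C(=O)N3[C@@H](Cc4ccccc4)COC3=O)[C@@H](c3ccc(O[Si](C(C)C)(C(C)C)C(C)C)c(OC)c3)O[C@@H]2[C@@H](CO[Si](C)(C)C(C)(C)C)O | intermediate
19 | [(1S,3S,4R)-1-[(1R)-2-(tert-butyldimethylsilyloxy)-1-hydroxyethyl]-3-[3-methoxy-4-(triisopropylsilyloxy)phenyl]-2-oxaspiro[4.5]deca-6,9-dien-4-yl]methanol (7S,8R,7'S,8'R) | C1=CCC=CC12[C@H](CO)[C@@H](c3ccc(O[Si](C(C)C)(C(C)C)C(C)C)c(OC)c3)O[C@@H]2[C@@H](CO[Si](C)(C)C(C)(C)C)O | intermediate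
20 | [(1S,3S,4R)-1-[(1R)-2-(tert-butyldimethylsilyloxy)-1-hydroxyethyl]-3-[3-methoxy-4-(triisopropylsilyloxy)phenyl]-2-oxaspiro[4.5]deca-6,9-dien-4-yl]methyl acetate | C1=CCC=CC12[C@H](COC(C)=O)[C@@H](c3ccc(O[Si](C(C)C)(C(C)C)C(C)C)c(OC)c3)O[C@@H]2[C@@H](CO[Si](C)(C)C(C)(C)C)O | intermediate
21 | dihydroconiferyl alcohol, 4-(3-hydroxypropyl)-2-methoxyphenol | OCCCc1ccc(O)c(OC)c1 | starting material
22 | tert-butyl{4-[3-(tert-butyldimethylsilyloxy)propyl]-2-methoxyphenoxy}dimethylsilane | CC(C)(C)[Si](C)(C)OCCCc1ccc(O[Si](C)(C)C(C)(C)C)c(OC)c1 | intermediate (not isolated)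
23 | 4-[3-(tert-butyldimethylsilyloxy)propyl]-2-methoxyphenol | CC(C)(C)[Si](C)(C)OCCCc1ccc(O)c(OC)c1 | intermediate
24 | [(1S,3S,4R)-1-[(1S)-2-(tert-butyldimethylsilyloxy)-1-{4-[3-(tert-butyldimethylsilyloxy)propyl]-2-methoxyphenoxy}ethyl]-3-[3-methoxy-4-(triisopropylsilyloxy)phenyl]-2-oxaspiro[4.5]deca-6,9-dien-4-yl]methyl acetate (7S,8S,7'S,8'R) | C1=CCC=CC12[C@H](COC(C)=O)[C@@H](c3ccc(O[Si](C(C)C)(C(C)C)C(C)C)c(OC)c3)O[C@@H]2[C@H](CO[Si](C)(C)C(C)(C)C)Oc2ccc(CCCO[Si](C)(C)C(C)(C)C)cc2OC | intermediate
25 | the 8-oxo derivative of 24 (cyclohexa-2,5-dienone, lignan C4=O) | O=C1C=CC2(C=C1)[C@H](COC(C)=O)[C@@H](c1ccc(O[Si](C(C)C)(C(C)C)C(C)C)c(OC)c1)O[C@@H]2[C@H](CO[Si](C)(C)C(C)(C)C)Oc1ccc(CCCO[Si](C)(C)C(C)(C)C)cc1OC | intermediate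
26 | (1S,3S,4R)-1-[(1S)-2-(tert-butyldimethylsilyloxy)-1-{4-[3-(tert-butyldimethylsilyloxy)propyl]-2-methoxyphenoxy}ethyl]-4-(hydroxymethyl)-3-[3-methoxy-4-(triisopropylsilyloxy)phenyl]-2-oxaspiro[4.5]deca-6,9-dien-8-one | O=C1C=CC2(C=C1)[C@H](CO)[C@@H](c1ccc(O[Si](C(C)C)(C(C)C)C(C)C)c(OC)c1)O[C@@H]2[C@H](CO[Si](C)(C)C(C)(C)C)Oc1ccc(CCCO[Si](C)(C)C(C)(C)C)cc1OC | intermediate (not isolated)
27 | tricyclic enone (1S,2R,7S,8S,7'S,8'R): 26 with O9' bonded to C2 (cis-fused oxolane O9'–C9'–C8'–C1–C2), C3H2, C4=O conjugated to C5=C6 | O=C1C=C[C@@]2([C@H]3C1)[C@H](CO3)[C@@H](c1ccc(O[Si](C(C)C)(C(C)C)C(C)C)c(OC)c1)O[C@@H]2[C@H](CO[Si](C)(C)C(C)(C)C)Oc1ccc(CCCO[Si](C)(C)C(C)(C)C)cc1OC | intermediate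
28 | C3-hydroxy derivative of 27 (1S,2S,7S,8S,7'S,8'R; C3 either configuration) | O=C1C=C[C@@]2([C@H]3C1O)[C@H](CO3)[C@@H](c1ccc(O[Si](C(C)C)(C(C)C)C(C)C)c(OC)c1)O[C@@H]2[C@H](CO[Si](C)(C)C(C)(C)C)Oc1ccc(CCCO[Si](C)(C)C(C)(C)C)cc1OC | intermediate
29 | diosphenol: the 7-hydroxy analogue of 30 (lignan C3–OH; 1S,7S,8S,7'S,8'R) | OC1=C[C@]2(C=CC1=O)[C@H](CO)[C@@H](c1ccc(O[Si](C(C)C)(C(C)C)C(C)C)c(OC)c1)O[C@@H]2[C@H](CO[Si](C)(C)C(C)(C)C)Oc1ccc(CCCO[Si](C)(C)C(C)(C)C)cc1OC | intermediate (not isolated)
30 | (1S,3S,4R,5S)-1-[(1S)-2-(tert-butyldimethylsilyloxy)-1-{4-[3-(tert-butyldimethylsilyloxy)propyl]-2-methoxyphenoxy}ethyl]-4-(hydroxymethyl)-7-methoxy-3-[3-methoxy-4-(triisopropylsilyloxy)phenyl]-2-oxaspiro[4.5]deca-6,9-dien-8-one | COC1=C[C@]2(C=CC1=O)[C@H](CO)[C@@H](c1ccc(O[Si](C(C)C)(C(C)C)C(C)C)c(OC)c1)O[C@@H]2[C@H](CO[Si](C)(C)C(C)(C)C)Oc1ccc(CCCO[Si](C)(C)C(C)(C)C)cc1OC | intermediate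
31 | CNP0252711.1, (1S,3S,4R,5S)-1-[(1S)-2-hydroxy-1-[4-(3-hydroxypropyl)-2-methoxyphenoxy]ethyl]-3-(4-hydroxy-3-methoxyphenyl)-4-(hydroxymethyl)-7-methoxy-2-oxaspiro[4.5]deca-6,9-dien-8-one (lignan descriptors 1S,7S,8S,7'S,8'R) | COC1=C[C@]2(C=CC1=O)[C@H](CO)[C@@H](c1ccc(O)c(OC)c1)O[C@@H]2[C@H](CO)Oc1ccc(CCCO)cc1OC | target

## Step count and least certain steps

Total: 19 steps. Longest linear sequence: 17 steps (steps 1–8, 10–12 and 14–19, from benzoic acid); steps 9 and 13 prepare the two aryl partners.

Step 10 (key step). The enolate carbon is next to the quaternary C1, so enolisation and addition to an electron-rich aldehyde may be incomplete. The boron triflate may open the epoxide during enolisation. In the acid stage, 6-endo opening at C8, participation of the imide carbonyl oxygen, or ionisation at the benzylic C7' position with loss of configuration may compete. The fallback keeps the same two bonds but separates the events so that the epoxide never meets the boron triflate. Setting out from 12, the primary hydroxyl would be silylated to the allyl silyl ether F1. The boron aldol reaction with 16 under the conditions of step 10 would give the syn-aldol adduct F2. HF·pyridine would free the allylic alcohol F3 (the aryl silyl ether is stable to it). Sharpless epoxidation with the same D-tartrate would give the epoxy alcohol F4. With additional Ti(OiPr)4 the titanium-bound 2,3-epoxy alcohol is opened selectively at its C3 (C7) by the C7' hydroxyl, giving the diol F5. Silylation of the primary hydroxyl of F5 returns to 18.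

Step 14. Displacement at the hindered C8 oxyphosphonium ion may be outrun by elimination toward C7 or C9, or by participation of the ring B oxygen, which would lead to retention or ring enlargement. The fallback replaces redox activation by a sulfonate displacement with a charged nucleophile. From 20, Tf2O and 2,6-di-tert-butylpyridine at −78 °C would give the C8 triflate F6. Phenol 23 with Cs2CO3 in DMF at low temperature would then displace it with inversion, rejoining the route at 24.

Step 15. Hydrogen abstraction at the benzylic ether position C7' or at the ArCH2 group may compete with the doubly allylic C4 position, and over-oxidation may follow. The fallback replaces the radical C–H oxidation by a pericyclic hydroxylation. From 24, SeO2/t-BuOOH (ene reaction, then 2,3-sigmatropic shift) would give the doubly allylic dienol F7 as a mixture at C4. MnO2, which oxidises only allylic alcohols, would take F7 to 25.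

Step 16. The conjugate addition may be slow or reversible under the carbonate conditions, methoxide may add intermolecularly, or the aryl silyl ether may be partly lost in basic methanol. In that case 26 would be isolated after a short methanolysis and treated with KN(SiMe3)2 in THF at −78 °C. The alkoxide and the ring-closed potassium enolate F8 (C3=C4–OK) equilibrate, and only F8 reacts with 2-(phenylsulfonyl)-3-phenyloxaziridine, so the equilibrium is drained into 28 directly. This fallback trades the thermodynamic ring closure for kinetic trapping and skips 27.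

Step 18. The ambident diosphenolate may be methylated on carbon (C2), the released C9' alkoxide may be methylated before it is protonated, or the C9' hydroxyl may re-add. The fallback reverses the order of events. From 28, the C3 hydroxyl would be methylated under non-basic conditions (Me3OBF4, 1,8-bis(dimethylamino)naphthalene, CH2Cl2) to the α-methoxy ketone F9. DBU would then induce the β-elimination, which gives 30 directly with no diosphenolate involved.

## Further compounds

F1 | step 10 | (S)-4-benzyl-3-(2-{1-[(E)-3-(tert-butyldimethylsilyloxy)prop-1-en-1-yl]cyclohexa-2,5-dien-1-yl}acetyl)oxazolidin-2-one | CC(C)(C)[Si](C)(C)OC/C=C/C1(CC(=O)N2[C@@H](Cc3ccccc3)COC2=O)C=CCC=C1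
F2 | step 10 | (S)-4-benzyl-3-[(2S,3S)-2-{1-[(E)-3-(tert-butyldimethylsilyloxy)prop-1-en-1-yl]cyclohexa-2,5-dien-1-yl}-3-hydroxy-3-[3-methoxy-4-(triisopropylsilyloxy)phenyl]propanoyl]oxazolidin-2-one | CC(C)(C)[Si](C)(C)OC/C=C/C1(C=CCC=C1)[C@H](C(=O)N1[C@@H](Cc2ccccc2)COC1=O)[C@H](O)c1ccc(O[Si](C(C)C)(C(C)C)C(C)C)c(OC)c1
F3 | step 10 | (S)-4-benzyl-3-[(2S,3S)-3-hydroxy-2-{1-[(E)-3-hydroxyprop-1-en-1-yl]cyclohexa-2,5-dien-1-yl}-3-[3-methoxy-4-(triisopropylsilyloxy)phenyl]propanoyl]oxazolidin-2-one | OC/C=C/C1(C=CCC=C1)[C@H](C(=O)N1[C@@H](Cc2ccccc2)COC1=O)[C@H](O)c1ccc(O[Si](C(C)C)(C(C)C)C(C)C)c(OC)c1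
F4 | step 10 | (S)-4-benzyl-3-[(2S,3S)-3-hydroxy-2-{1-[(2R,3R)-3-(hydroxymethyl)oxiran-2-yl]cyclohexa-2,5-dien-1-yl}-3-[3-methoxy-4-(triisopropylsilyloxy)phenyl]propanoyl]oxazolidin-2-one | OC[C@H]1O[C@@H]1C1(C=CCC=C1)[C@H](C(=O)N1[C@@H](Cc2ccccc2)COC1=O)[C@H](O)c1ccc(O[Si](C(C)C)(C(C)C)C(C)C)c(OC)c1
F5 | step 10 | (S)-4-benzyl-3-{[(1S,3S,4S)-1-[(1R)-1,2-dihydroxyethyl]-3-[3-methoxy-4-(triisopropylsilyloxy)phenyl]-2-oxaspiro[4.5]deca-6,9-dien-4-yl]carbonyl}oxazolidin-2-one | C1=CCC=CC12[C@H](C(=O)N3[C@@H](Cc4ccccc4)COC3=O)[C@@H](c3ccc(O[Si](C(C)C)(C(C)C)C(C)C)c(OC)c3)O[C@@H]2[C@@H](CO)O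
F6 | step 14 | C8 trifluoromethanesulfonate of 20 (7S,8R,7'S,8'R) | C1=CCC=CC12[C@H](COC(C)=O)[C@@H](c3ccc(O[Si](C(C)C)(C(C)C)C(C)C)c(OC)c3)O[C@@H]2[C@@H](CO[Si](C)(C)C(C)(C)C)OS(=O)(=O)C(F)(F)F
F7 | step 15 | 8-hydroxy derivative of 24 (doubly allylic dienol at lignan C4, either configuration) | OC1C=CC2(C=C1)[C@H](COC(C)=O)[C@@H](c1ccc(O[Si](C(C)C)(C(C)C)C(C)C)c(OC)c1)O[C@@H]2[C@H](CO[Si](C)(C)C(C)(C)C)Oc1ccc(CCCO[Si](C)(C)C(C)(C)C)cc1OC
F8 | step 16 | potassium C3=C4 dienolate of 27 | [K+].[O-]C1C=C[C@@]2([C@H]3C=1)[C@H](CO3)[C@@H](c1ccc(O[Si](C(C)C)(C(C)C)C(C)C)c(OC)c1)O[C@@H]2[C@H](CO[Si](C)(C)C(C)(C)C)Oc1ccc(CCCO[Si](C)(C)C(C)(C)C)cc1OC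
F9 | step 18 | C3-methoxy derivative of 27 (methyl ether of 28, C3 either configuration) | O=C1C=C[C@@]2([C@H]3C1OC)[C@H](CO3)[C@@H](c1ccc(O[Si](C(C)C)(C(C)C)C(C)C)c(OC)c1)O[C@@H]2[C@H](CO[Si](C)(C)C(C)(C)C)Oc1ccc(CCCO[Si](C)(C)C(C)(C)C)cc1OC
A1 | alternative 1 | 2-(2,2-dimethoxyethyl)prop-2-enal | C=C(CC(OC)OC)C=O
A2 | alternative 1 | (E)-3-(tert-butyldimethylsilyloxy)-N,N-dimethylbuta-1,3-dien-1-amine | CN(C)/C=C/C(=C)O[Si](C)(C)C(C)(C)C
A3 | alternative 1 | (S)-1-(2,2-dimethoxyethyl)-4-oxocyclohex-2-ene-1-carbaldehyde | O=C1C=C[C@](C=O)(CC1)CC(OC)OC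
A4 | alternative 2 | ring B carbaldehyde (7S,8S,7'S,8'R; C1 epimers): oxolane with H and CHO at C1, CH2OSi(t-Bu)Me2 at C8', 4-(tert-butyldimethylsilyloxy)-3-methoxyphenyl at C7' and the silylated aryloxy chain at C7 | O=CC1[C@H](CO[Si](C)(C)C(C)(C)C)[C@@H](c2ccc(O[Si](C)(C)C(C)(C)C)c(OC)c2)O[C@@H]1[C@H](CO[Si](C)(C)C(C)(C)C)Oc1ccc(CCCO[Si](C)(C)C(C)(C)C)cc1OC
A5 | alternative 2 | 1-methoxybut-3-en-2-one | COCC(=O)C=C
A6 | alternative 2 | spiro 2-methoxycyclohex-2-enone, the 5,6-dihydro analogue of the tetrakis(tert-butyldimethylsilyl) ether of 31 | COC1=C[C@]2(CCC1=O)[C@H](CO[Si](C)(C)C(C)(C)C)[C@@H](c1ccc(O[Si](C)(C)C(C)(C)C)c(OC)c1)O[C@@H]2[C@H](CO[Si](C)(C)C(C)(C)C)Oc1ccc(CCCO[Si](C)(C)C(C)(C)C)cc1OC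
A7 | alternative 3 | para-quinone methide: 2-methoxy-4-alkylidenecyclohexa-2,5-dienone with exocyclic C1=C7 and the (8R) silylated aryloxy chain | COC1=CC(=C[C@H](CO[Si](C)(C)C(C)(C)C)Oc2ccc(CCCO[Si](C)(C)C(C)(C)C)cc2OC)C=CC1=O
A8 | alternative 3 | (2R,3R)-2-[4-(tert-butyldimethylsilyloxy)-3-methoxyphenyl]-3-vinyloxirane | C=C[C@H]1O[C@@H]1c1ccc(O[Si](C)(C)C(C)(C)C)c(OC)c1
A9 | alternative 3 | spirodienone with vinyl at C8' (silylated at the phenol, C9 and the propyl chain) | COC1=C[C@]2(C=CC1=O)[C@H](C=C)[C@@H](c1ccc(O[Si](C)(C)C(C)(C)C)c(OC)c1)O[C@@H]2[C@H](CO[Si](C)(C)C(C)(C)C)Oc1ccc(CCCO[Si](C)(C)C(C)(C)C)cc1OC
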